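**Retrosynthetic overview**

- Target 25 is traced back through C2 bromination of the indole and N-detosylation to the 2-aminoimidazoline, which comes from the imidazolidin-2-one 18 by O-ethylation and ammonolysis.
- Feature carrying the strategy: N3–C4–C5 of the imidazoline ring plus C2 are the N–C3–C2–C1 chain of a 3-amino-3-(indol-3-yl)propanoic acid. Inserting a nitrogen (N1) between C5 and the carboxyl carbon turns that carbon into C2.
- Key disconnection: Curtius rearrangement of the Boc-β-amino acid 13 forms C5–N1, and the carbamate nitrogen captures the isocyanate to form N3–C2. The imidazolidinone is the only ring formed in the route; the indole is bought.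
- Acid 13 comes from a sulfinimine Mannich addition of the tert-butyl acetate enolate to the (R)-tert-butanesulfinyl imine of N-tosyl-5-bromoindole-3-carbaldehyde, which sets C4.

Key step: step 6

Remark: the target is taken as the free base drawn, and guanidine intermediates are carried as tetrafluoroborate salts where stated. The sense of induction in step 3 is assigned from the closed transition-state model for titanium enolate additions to N-tert-butanesulfinyl aldimines.

**Route**

Step 1
Reactants: 1 5-bromo-1H-indole-3-carbaldehyde; 2 p-toluenesulfonyl chloride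
Product: 3 5-bromo-1-tosyl-1H-indole-3-carbaldehyde
Conditions: NaH (1.2 equiv), THF, 0 °C; then 2 (1.1 equiv), 0 °C to rt
Reagents that add atoms: p-toluenesulfonyl chloride, Cc1ccc(S(=O)(=O)Cl)cc1
Why: N-sulfonylation of the sodium salt of the acidic formyl-indole N–H, which installs an electron-withdrawing group that later keeps the indol-3-ylmethyl C–N bond from ionising under acid, electrophile and base.

Step 2
Reactants: 3 5-bromo-1-tosyl-1H-indole-3-carbaldehyde; 4 (R)-2-methylpropane-2-sulfinamide
Product: 5 (R,E)-N-[(5-bromo-1-tosyl-1H-indol-3-yl)methylidene]-2-methylpropane-2-sulfinamide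
Conditions: Ti(OEt)4 (2 equiv), THF, 60 °C; brine, filtration
Reagents that add atoms: (R)-2-methylpropane-2-sulfinamide, CC(C)(C)[S@@](=O)N
Why: Lewis-acid-mediated condensation of an aryl aldehyde with a sulfinamide, in which Ti(OEt)4 activates the carbonyl and takes up the water, and the E imine is the thermodynamic product.

Step 3
Reactants: 5 (R,E)-N-sulfinyl aldimine; 6 tert-butyl acetate
Product: 9 tert-butyl (3S)-3-(5-bromo-1-tosyl-1H-indol-3-yl)-3-{[(R)-tert-butylsulfinyl]amino}propanoate, via lithium enolate 7 (not isolated), via titanium enolate 8 (not isolated)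
Conditions: LiN(i-Pr)2 (2.0 equiv), 6 (2.1 equiv), THF, −78 °C; ClTi(Oi-Pr)3 (4 equiv), −78 °C; then 5, −78 °C; aq. NH4Cl
Reagents that add atoms: tert-butyl acetate, CC(=O)OC(C)(C)C
Why: Mannich addition of a titanium ester enolate to an N-sulfinyl aldimine through a closed chair transition state in which titanium is held by the sulfinyl oxygen and imine nitrogen and the tert-butyl group points away, so the enolate should reach the Si face of the (R)-sulfinyl E imine and set C3 as S (the future C4), the slight excess of ester over amide base leaving no base to metalate indole C2.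

Step 4
Reactants: 9 sulfinamide tert-butyl ester; 10 hydrogen chloride
Product: 11 (3S)-3-amino-3-(5-bromo-1-tosyl-1H-indol-3-yl)propanoic acid hydrochloride
Conditions: 4 M HCl in 1,4-dioxane, rt, 16 h; evaporate, triturate with Et2O
Reagents that add atoms: hydrogen chloride, Cl
Why: acidolysis in which chloride cleaves the protonated sulfinamide at sulfur and the tert-butyl ester loses isobutene, so auxiliary and ester are removed together (an ester cleavage after Boc introduction would not be selective) while the sulfonylated indole keeps the benzylic C–N bond and its configuration intact.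

Step 5
Reactants: 11 amino acid hydrochloride; 12 di-tert-butyl dicarbonate
Product: 13 (3S)-3-(5-bromo-1-tosyl-1H-indol-3-yl)-3-[(tert-butoxycarbonyl)amino]propanoic acid
Conditions: 12 (1.3 equiv), NaHCO3 (3 equiv), THF/H2O 1:1, rt; acidify to pH 3 with aq. KHSO4, extract
Reagents that add atoms: di-tert-butyl dicarbonate, CC(C)(C)OC(=O)OC(=O)OC(C)(C)C
Why: standard N-acylation of an amino acid with Boc2O in aqueous bicarbonate, conditions under which the N-sulfonylindole and the stereocentre are not touched.

Step 6
Reactants: 13 Boc-β-amino acid; 14 diphenylphosphoryl azide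
Product: 17 tert-butyl (5R)-5-(5-bromo-1-tosyl-1H-indol-3-yl)-2-oxoimidazolidine-1-carboxylate, via acyl azide 15 (not isolated), via isocyanate 16 (not isolated)
Conditions: 14 (1.1 equiv), Et3N (1.2 equiv), dry toluene (0.05 M), rt 1 h, then 85 °C, 3 h
Reagents that add atoms: diphenylphosphoryl azide, [N-]=[N+]=NP(=O)(Oc1ccccc1)Oc1ccccc1
Why: The carboxylate attacks phosphorus and the released azide acylates to give acyl azide 15, which on heating loses N2 with a concerted 1,2-shift of the CH2 group from carbon to nitrogen (Curtius rearrangement), forming C5–N1 and making the former carboxyl carbon the isocyanate carbon of 16, the future C2. The carbamate N–H on C4 then adds to that digonal carbon and forms N3–C2, a five-membered ring closure by nucleophilic addition to a heterocumulene (5-exo-dig with respect to the C=O bond); the imidazolidinone is the only ring made. The closest known reaction type is the Curtius rearrangement of N-alkoxycarbonyl β-amino acids such as aspartic acid derivatives, which gives 1-alkoxycarbonyl-imidazolidin-2-ones by the same internal capture. No stereocentre is created, and the existing one is neither the migrating carbon nor acidic towards Et3N, so the S centre of 13 should appear unchanged as 5R in 17 (the descriptor changes only because CH2N now outranks the indolyl carbon). The step needs chemoselectivity only: capture by the neighbouring carbamate nitrogen must outrun water, a second molecule or diphenyl phosphate, which the five-membered geometry, the dilution in dry toluene and the absence of any alcohol or amine should secure.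

Step 7
Reactants: 17 N-Boc imidazolidinone
Product: 18 (4R)-4-(5-bromo-1-tosyl-1H-indol-3-yl)imidazolidin-2-one
Conditions: TFA/CH2Cl2 1:4, 0 °C to rt
Reagents that add atoms: none
Why: acidolysis of the acyl-urea-type tert-butyl carbamate with loss of isobutene and CO2, to which the urea, sulfonamide and aryl bromide are inert and under which the deactivated indole does not ionise C4–N3.

Step 8
Reactants: 18 imidazolidin-2-one; 19 triethyloxonium tetrafluoroborate
Product: 20 (4R)-4-(5-bromo-1-tosyl-1H-indol-3-yl)-2-ethoxy-4,5-dihydro-1H-imidazol-3-ium tetrafluoroborate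
Conditions: 19 (1.5 equiv), CH2Cl2, rt, argon; evaporate, use crude
Reagents that add atoms: triethyloxonium tetrafluoroborate, CC[O+](CC)CC.F[B-](F)(F)F
Why: O-alkylation of a urea at its carbonyl oxygen, the most nucleophilic site, by a hard trialkyloxonium salt gives the isouronium salt, while the sulfonamide and the deactivated indole do not compete.

Step 9
Reactants: 20 isouronium tetrafluoroborate; 21 ammonia
Product: 22 (4R)-2-amino-4-(5-bromo-1-tosyl-1H-indol-3-yl)-4,5-dihydro-1H-imidazol-3-ium tetrafluoroborate
Conditions: NH3 (7 M in MeOH, excess), sealed tube, rt to 50 °C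
Reagents that add atoms: ammonia, N
Why: addition–elimination of ammonia at the isouronium carbon with loss of ethanol, the classical isourea-to-guanidine conversion, run while the tosyl group still prevents elimination across C4–N3.

Step 10
Reactants: 22 N-tosyl guanidinium tetrafluoroborate
Product: 23 (4R)-4-(5-bromo-1H-indol-3-yl)-4,5-dihydro-1H-imidazol-2-amine
Conditions: Cs2CO3 (3 equiv), THF/MeOH 2:1, rt to 40 °C; evaporate, wash aqueous solution of the salt with Et2O, then cold 1 M aq. NaOH, extract with CHCl3/i-PrOH 3:1
Reagents that add atoms: none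
Why: methoxide formed from Cs2CO3 attacks the sulfonyl sulfur and releases the indolide as leaving group, while the carbonate medium leaves the guanidine largely protonated and so poorly reactive towards the methyl tosylate formed, and the mild temperature should keep the C4 centre from eliminating.

Step 11
Reactants: 23 detosylated 2-aminoimidazoline; 24 N-bromosuccinimide
Product: 25 (4R)-4-(2,5-dibromo-1H-indol-3-yl)-4,5-dihydro-1H-imidazol-2-amine
Conditions: 24 (1.0 equiv), anhydrous AcOH, rt, dark, N2; then cold 1 M aq. NaOH, extract with CHCl3/i-PrOH 3:1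
Reagents that add atoms: N-bromosuccinimide, O=C1CCC(=O)N1Br
Why: electrophilic bromination of a 3-substituted N–H indole, which proceeds by attack at C3, 1,2-shift of bromine to C2 and rearomatisation, with the guanidine shielded from N-bromination as its acetate salt and the brominated benzo ring too deactivated to compete for one equivalent.

**Compound list**

1 | 5-bromo-1H-indole-3-carbaldehyde | O=Cc1c[nH]c2ccc(Br)cc12 | starting material
2 | p-toluenesulfonyl chloride | Cc1ccc(S(=O)(=O)Cl)cc1 | starting material
3 | 5-bromo-1-tosyl-1H-indole-3-carbaldehyde | O=Cc1cn(S(=O)(=O)c2ccc(C)cc2)c2ccc(Br)cc12 | intermediate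
4 | (R)-2-methylpropane-2-sulfinamide | CC(C)(C)[S@@](=O)N | starting material
5 | (R,E)-N-[(5-bromo-1-tosyl-1H-indol-3-yl)methylidene]-2-methylpropane-2-sulfinamide | CC(C)(C)[S@@](=O)/N=C/c1cn(S(=O)(=O)c2ccc(C)cc2)c2ccc(Br)cc12 | intermediate
6 | tert-butyl acetate | CC(=O)OC(C)(C)C | starting material
7 | lithium enolate of tert-butyl acetate | [Li]OC(=C)OC(C)(C)C | intermediate (not isolated)
8 | triisopropoxytitanium enolate of tert-butyl acetate | C=C(OC(C)(C)C)O[Ti](OC(C)C)(OC(C)C)OC(C)C | intermediate (not isolated)
9 | tert-butyl (3S)-3-(5-bromo-1-tosyl-1H-indol-3-yl)-3-{[(R)-tert-butylsulfinyl]amino}propanoate | CC(C)(C)[S@@](=O)N[C@H](c1cn(S(=O)(=O)c2ccc(C)cc2)c2ccc(Br)cc12)CC(=O)OC(C)(C)C | intermediate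
10 | hydrogen chloride | Cl | starting material
11 | (3S)-3-amino-3-(5-bromo-1-tosyl-1H-indol-3-yl)propanoic acid hydrochloride | Cl.N[C@H](c1cn(S(=O)(=O)c2ccc(C)cc2)c2ccc(Br)cc12)CC(=O)O | intermediate
12 | di-tert-butyl dicarbonate | CC(C)(C)OC(=O)OC(=O)OC(C)(C)C | starting material
13 | (3S)-3-(5-bromo-1-tosyl-1H-indol-3-yl)-3-[(tert-butoxycarbonyl)amino]propanoic acid | CC(C)(C)OC(=O)N[C@H](c1cn(S(=O)(=O)c2ccc(C)cc2)c2ccc(Br)cc12)CC(=O)O | intermediate
14 | diphenylphosphoryl azide | [N-]=[N+]=NP(=O)(Oc1ccccc1)Oc1ccccc1 | starting material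
15 | (3S)-3-(5-bromo-1-tosyl-1H-indol-3-yl)-3-[(tert-butoxycarbonyl)amino]propanoyl azide | CC(C)(C)OC(=O)N[C@H](c1cn(S(=O)(=O)c2ccc(C)cc2)c2ccc(Br)cc12)CC(=O)N=[N+]=[N-] | intermediate (not isolated)
16 | tert-butyl N-[(1R)-1-(5-bromo-1-tosyl-1H-indol-3-yl)-2-isocyanatoethyl]carbamate | CC(C)(C)OC(=O)N[C@H](c1cn(S(=O)(=O)c2ccc(C)cc2)c2ccc(Br)cc12)CN=C=O | intermediate (not isolated)
17 | tert-butyl (5R)-5-(5-bromo-1-tosyl-1H-indol-3-yl)-2-oxoimidazolidine-1-carboxylate | CC(C)(C)OC(=O)N1[C@H](c2cn(S(=O)(=O)c3ccc(C)cc3)c3ccc(Br)cc23)CNC1=O | intermediate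
18 | (4R)-4-(5-bromo-1-tosyl-1H-indol-3-yl)imidazolidin-2-one | O=C1N[C@H](c2cn(S(=O)(=O)c3ccc(C)cc3)c3ccc(Br)cc23)CN1 | intermediate
19 | triethyloxonium tetrafluoroborate | CC[O+](CC)CC.F[B-](F)(F)F | starting material
20 | (4R)-4-(5-bromo-1-tosyl-1H-indol-3-yl)-2-ethoxy-4,5-dihydro-1H-imidazol-3-ium tetrafluoroborate | CCOC1=[NH+][C@H](c2cn(S(=O)(=O)c3ccc(C)cc3)c3ccc(Br)cc23)CN1.F[B-](F)(F)F | intermediate
21 | ammonia | N | starting material
22 | (4R)-2-amino-4-(5-bromo-1-tosyl-1H-indol-3-yl)-4,5-dihydro-1H-imidazol-3-ium tetrafluoroborate | NC1=[NH+][C@H](c2cn(S(=O)(=O)c3ccc(C)cc3)c3ccc(Br)cc23)CN1.F[B-](F)(F)F | intermediate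
23 | (4R)-4-(5-bromo-1H-indol-3-yl)-4,5-dihydro-1H-imidazol-2-amine | NC1=N[C@H](c2c[nH]c3ccc(Br)cc23)CN1 | intermediate
24 | N-bromosuccinimide | O=C1CCC(=O)N1Br | starting material
25 | (4R)-4-(2,5-dibromo-1H-indol-3-yl)-4,5-dihydro-1H-imidazol-2-amine | NC1=N[C@H](c2c(Br)[nH]c3ccc(Br)cc23)CN1 | target

**Step count**

Total steps: 11. Longest linear sequence: 11 steps (fully linear from 1).

**Steps most likely to fail**

Step 11. The bromination may go astray by N-bromination of the guanidine, by hydrolytic diversion of the 3-bromoindolenine to an oxindole, by a second bromination, or by acid-promoted ionisation at C4. The fallback brominates at the neutral urea stage and sets out from 18. Detosylation with Cs2CO3 in THF/MeOH at rt should give (4R)-4-(5-bromo-1H-indol-3-yl)imidazolidin-2-one F1. NBS (1.0 equiv) in THF at −20 to 0 °C should then give (4R)-4-(2,5-dibromo-1H-indol-3-yl)imidazolidin-2-one F2. O-Ethylation with Et3OBF4 in CH2Cl2 leads to (4R)-4-(2,5-dibromo-1H-indol-3-yl)-2-ethoxy-4,5-dihydro-1H-imidazol-3-ium tetrafluoroborate F3. Ammonolysis with NH3 in MeOH at rt and a cold aqueous NaOH work-up bring the sequence back to the route at 25.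

Step 10. The detosylation may suffer from N-methylation of the guanidine by the methyl tosylate formed, from base-induced elimination and re-addition across C4–N3 with loss of configuration, or from incomplete cleavage. The fallback masks the guanidine before the sulfonyl group is removed and sets out from 22. Boc2O (3 equiv), Et3N and DMAP in CH2Cl2, followed by an aqueous NaHCO3 wash, should give tert-butyl (4R)-4-(5-bromo-1-tosyl-1H-indol-3-yl)-2-[(tert-butoxycarbonyl)imino]imidazolidine-1-carboxylate F4. Cs2CO3 in THF/MeOH at rt then cleaves the sulfonamide of this neutral, non-basic compound to tert-butyl (4R)-4-(5-bromo-1H-indol-3-yl)-2-[(tert-butoxycarbonyl)imino]imidazolidine-1-carboxylate F5. A Boc group lost at this stage is of no consequence, since TFA in CH2Cl2 and a cold aqueous NaOH work-up remove both and return the sequence to the route at 23.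

Step 6. Ring closure by the weakly nucleophilic carbamate nitrogen may be outrun by intermolecular capture of the isocyanate (water, then amine, then symmetrical urea), or the Boc group may be lost on heating. The fallback intercepts the isocyanate with an alcohol and closes the ring separately, and sets out from 13. DPPA and Et3N in tert-butanol at 85 °C should give tert-butyl N-[(1R)-1-(5-bromo-1-tosyl-1H-indol-3-yl)-2-[(tert-butoxycarbonyl)amino]ethyl]carbamate F6. TFA in CH2Cl2 and a basic work-up give (1R)-1-(5-bromo-1-tosyl-1H-indol-3-yl)ethane-1,2-diamine F7. 1,1'-Carbonyldiimidazole in THF at rt then closes the urea and comes back to the route at 18.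

**Further compounds**

F1 | step 11 | (4R)-4-(5-bromo-1H-indol-3-yl)imidazolidin-2-one | O=C1N[C@H](c2c[nH]c3ccc(Br)cc23)CN1
F2 | step 11 | (4R)-4-(2,5-dibromo-1H-indol-3-yl)imidazolidin-2-one | O=C1N[C@H](c2c(Br)[nH]c3ccc(Br)cc23)CN1
F3 | step 11 | (4R)-4-(2,5-dibromo-1H-indol-3-yl)-2-ethoxy-4,5-dihydro-1H-imidazol-3-ium tetrafluoroborate | CCOC1=[NH+][C@H](c2c(Br)[nH]c3ccc(Br)cc23)CN1.F[B-](F)(F)F
F4 | step 10 | tert-butyl (4R)-4-(5-bromo-1-tosyl-1H-indol-3-yl)-2-[(tert-butoxycarbonyl)imino]imidazolidine-1-carboxylate | CC(C)(C)OC(=O)N=C1N[C@H](c2cn(S(=O)(=O)c3ccc(C)cc3)c3ccc(Br)cc23)CN1C(=O)OC(C)(C)C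
F5 | step 10 | tert-butyl (4R)-4-(5-bromo-1H-indol-3-yl)-2-[(tert-butoxycarbonyl)imino]imidazolidine-1-carboxylate | CC(C)(C)OC(=O)N=C1N[C@H](c2c[nH]c3ccc(Br)cc23)CN1C(=O)OC(C)(C)C
F6 | step 6 | tert-butyl N-[(1R)-1-(5-bromo-1-tosyl-1H-indol-3-yl)-2-[(tert-butoxycarbonyl)amino]ethyl]carbamate | CC(C)(C)OC(=O)N[C@H](c1cn(S(=O)(=O)c2ccc(C)cc2)c2ccc(Br)cc12)CNC(=O)OC(C)(C)C
F7 | step 6 | (1R)-1-(5-bromo-1-tosyl-1H-indol-3-yl)ethane-1,2-diamine | N[C@H](c1cn(S(=O)(=O)c2ccc(C)cc2)c2ccc(Br)cc12)CN
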